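**Retrosynthetic overview**
1. Macrocarpal N ⇐ ketal hydrolysis, thiolate tris-O-demethylation and CH2OSi → CHO oxidation of a fully protected 2-cyclopropyl-3,3-disubstituted cyclopentanone.
2. Cyclopentanone (last ring formed) ⇐ hydrogenation of a 4,4-disubstituted cyclopentenone ⇐ intramolecular aldol condensation of a 1,4-keto aldehyde; the α-stereocentre is set by equilibration.
3. Keto aldehyde ⇐ Nef reaction, LiAlH4 opening of a temporary chromanone ring and re-oxidation ⇐ key adduct from intermolecular Michael addition of a 3-methyl-4-isobutylchroman-2-one lithium enolate to a cis-cyclopropyl nitroalkene (joins aryl and terpenoid halves; quaternary centre set anti to i-Bu in the lactone ring).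
4. Chromanone (arene plus benzylic stereocentre) ⇐ organocatalytic Friedel–Crafts/hemiacetalisation of 3,5-dimethoxyphenol with (E)-5-methylhex-2-enal, then oxidation, α-methylation, diformylation, reduction, silylation; nitroalkene ⇐ ozonolysis of (+)-2-carene, Henry condensation with nitroethane, ketalisation.
5. Ring order: cyclopropane (chiral pool) and arene are bought; chromanone ring (temporary) → opened → cyclopentenone → cyclopentanone.

Assumption: the cyclopentanone α-carbon of the target is its thermodynamically preferred epimer (cyclopropyl trans to the CH(i-Bu)Ar arm), so it is fixed by base equilibration; (+)-2-carene is (1S,6R).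
Abbreviations: TBSOCH2 = (tert-butyldimethylsilyloxy)methyl; Cyp = (1R,3R)-2,2-dimethyl-3-[2-(2-methyl-1,3-dioxolan-2-yl)ethyl]cyclopropyl (cis, attached through C-1).

**Step 1**
Reactants: 1 3-methylbutanal
Product: 2 (E)-5-methylhex-2-enal
Conditions: Ph3P=CHCHO (0.9 equiv), toluene, 80 °C
Reagents that add atoms: (triphenylphosphoranylidene)acetaldehyde, O=CC=P(c1ccccc1)(c1ccccc1)c1ccccc1
Why: Wittig olefination with a stabilised ylide gives the E-enal, and the aliphatic aldehyde (in slight excess) reacts faster than the conjugated product, so double homologation stays minor.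

**Step 2**
Reactants: 2 (E)-5-methylhex-2-enal; 3 3,5-dimethoxyphenol
Product: 4 (4S)-4-isobutyl-5,7-dimethoxychroman-2-ol (both anomers)
Conditions: (R)-α,α-diphenylprolinol TMS ether (20 mol%), PhCO2H (20 mol%), toluene, 0 °C → rt
Reagents that add atoms: none
Why: Iminium-catalysed Friedel–Crafts-type Michael addition of the phenol ortho carbon followed by hemiacetalisation; the CPh2OTMS group of the (R)-catalyst shields one face of the E-iminium ion, so the arene adds to the other face and gives 4S.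

**Step 3**
Reactants: 4 (4S)-4-isobutyl-5,7-dimethoxychroman-2-ol
Product: 5 (4S)-4-isobutyl-5,7-dimethoxychroman-2-one
Conditions: TPAP (5 mol%), NMO, 4 Å MS, CH2Cl2, rt
Reagents that add atoms: none
Why: Ley–Griffith oxidation of a lactol to the lactone under neutral conditions that do not touch the electron-rich arene or the stereocentre.

**Step 4**
Reactants: 5 (4S)-4-isobutyl-5,7-dimethoxychroman-2-one
Product: 7 (3S,4S)-4-isobutyl-5,7-dimethoxy-3-methylchroman-2-one, via chromanone lithium enolate 6 (not isolated)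
Conditions: LDA, THF, −78 °C; MeI, −78 → −40 °C
Reagents that add atoms: iodomethane, CI
Why: Enolate alkylation; the 4-isobutyl group is pseudoaxial (peri strain with 5-OMe), so MeI enters anti to it (trans product); this centre is re-planarised in step 11.

**Step 5**
Reactants: 7 (3S,4S)-4-isobutyl-5,7-dimethoxy-3-methylchroman-2-one
Product: 8 (3S,4S)-4-isobutyl-5,7-dimethoxy-3-methyl-2-oxochromane-6,8-dicarbaldehyde
Conditions: Cl2CHOMe (6 equiv), TiCl4 (6 equiv), CH2Cl2, −20 °C → rt; ice-water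
Reagents that add atoms: dichloromethyl methyl ether, COC(Cl)Cl; water, O
Why: Double Rieche formylation at the only two free ring positions, each flanked by two oxygen substituents, so no regiochemical choice arises.

**Step 6**
Reactants: 8 (3S,4S)-4-isobutyl-5,7-dimethoxy-3-methyl-2-oxochromane-6,8-dicarbaldehyde
Product: 9 (3S,4S)-6,8-bis(hydroxymethyl)-4-isobutyl-5,7-dimethoxy-3-methylchroman-2-one
Conditions: NaBH4, THF–MeOH, −30 °C, 20 min; AcOH quench
Reagents that add atoms: none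
Why: Chemoselective borohydride reduction: aryl aldehydes are reduced within minutes at −30 °C while the aryl lactone survives.

**Step 7**
Reactants: 9 (3S,4S)-6,8-bis(hydroxymethyl)-4-isobutyl-5,7-dimethoxy-3-methylchroman-2-one
Product: 10 (3S,4S)-6,8-bis(TBSOCH2)-4-isobutyl-5,7-dimethoxy-3-methylchroman-2-one
Conditions: TBSCl, imidazole, DMF, rt
Reagents that add atoms: tert-butyldimethylsilyl chloride, CC(C)(C)[Si](C)(C)Cl
Why: Corey silylation masks the two formyl groups at the alcohol level so they tolerate the enolate, hydride and base chemistry that follows.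

**Step 8**
Reactants: 11 (+)-2-carene
Product: 13 (1S,3R)-2,2-dimethyl-3-(3-oxobutyl)cyclopropane-1-carbaldehyde, via secondary ozonide 12 (not isolated)
Conditions: O3, CH2Cl2, −78 °C; Me2S, −78 °C → rt
Reagents that add atoms: ozone, [O-][O+]=O
Why: Criegee ozonolysis with reductive work-up cleaves the ring alkene to the cis keto aldehyde without touching the two cyclopropane stereocentres, which are those of the target.

**Step 9**
Reactants: 13 (1S,3R)-2,2-dimethyl-3-(3-oxobutyl)cyclopropane-1-carbaldehyde; 14 nitroethane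
Product: 17 4-[(1R,3R)-2,2-dimethyl-3-((E)-2-nitroprop-1-en-1-yl)cyclopropyl]butan-2-one, via nitro alcohol 15 (not isolated), via nitro mesylate 16 (not isolated)
Conditions: EtNO2 (excess), TMG (10 mol%), THF, 0 °C; concentrate; MsCl, Et3N, CH2Cl2, −10 °C → rt
Reagents that add atoms: none
Why: Henry (nitroaldol) addition occurs only at the aldehyde (the far more acidic nitroalkane outcompetes ketone enolisation and cyclopropyl-CHO epimerisation), and mesylation/E1cB elimination gives the thermodynamic E-nitroalkene.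

**Step 10**
Reactants: 17 4-[(1R,3R)-2,2-dimethyl-3-((E)-2-nitroprop-1-en-1-yl)cyclopropyl]butan-2-one
Product: 18 2-{2-[(1R,3R)-2,2-dimethyl-3-((E)-2-nitroprop-1-en-1-yl)cyclopropyl]ethyl}-2-methyl-1,3-dioxolane
Conditions: TMSOCH2CH2OTMS, TMSOTf (5 mol%), CH2Cl2, −78 °C; pyridine quench
Reagents that add atoms: 1,2-bis(trimethylsilyloxy)ethane, C[Si](C)(C)OCCO[Si](C)(C)C
Why: Noyori ketalisation protects the methyl ketone at low temperature without harming the nitroalkene or the cyclopropane.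

**Step 11**
Reactants: 10 (3S,4S)-6,8-bis(TBSOCH2)-4-isobutyl-5,7-dimethoxy-3-methylchroman-2-one; 18 2-{2-[(1R,3R)-2,2-dimethyl-3-((E)-2-nitroprop-1-en-1-yl)cyclopropyl]ethyl}-2-methyl-1,3-dioxolane
Product: 21 (3R,4R)-6,8-bis(TBSOCH2)-3-(1-Cyp-2-nitropropyl)-4-isobutyl-5,7-dimethoxy-3-methylchroman-2-one (epimers at both side-chain CH carbons), via silylated lactone lithium enolate 19 (not isolated), via lithium nitronate 20 (not isolated)
Conditions: LDA (1.05 equiv), THF, −78 °C, 1 h; 18 (1.2 equiv), −78 °C, 2 h; AcOH, −78 °C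
Reagents that add atoms: none
Why: Michael addition of a lithium lactone enolate to a nitroalkene (the fragment-joining C–C bond): the pseudoaxial 4-isobutyl group blocks one enolate face, so the acceptor adds anti to it and the quaternary centre is fixed as 3R (side chain trans, methyl cis to i-Bu), while the CH(Cyp) and CH(NO2) centres form as mixtures that are equilibrated in step 16 or destroyed in step 12.

**Step 12**
Reactants: 21 (3R,4R)-6,8-bis(TBSOCH2)-3-(1-Cyp-2-nitropropyl)-4-isobutyl-5,7-dimethoxy-3-methylchroman-2-one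
Product: 23 (3R,4R)-6,8-bis(TBSOCH2)-3-(1-Cyp-2-oxopropyl)-4-isobutyl-5,7-dimethoxy-3-methylchroman-2-one, via potassium nitronate 22 (not isolated)
Conditions: KOtBu, THF, −40 °C; then aq. TiCl3, NH4OAc (pH ≈ 6), THF–H2O, 0 °C → rt
Reagents that add atoms: water, O
Why: McMurry variant of the Nef reaction: Ti(III) reduces the nitronate to the imine, which hydrolyses to the methyl ketone at a buffered pH that spares the lactone (no α-H left), the dioxolane and the benzylic silyl ethers.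

**Step 13**
Reactants: 23 (3R,4R)-6,8-bis(TBSOCH2)-3-(1-Cyp-2-oxopropyl)-4-isobutyl-5,7-dimethoxy-3-methylchroman-2-one
Product: 24 (2R)-3-Cyp-2-{(1S)-1-[2-hydroxy-4,6-dimethoxy-3,5-bis(TBSOCH2)phenyl]-3-methylbutyl}-2-methylpentane-1,4-diol (epimers at C-3 and C-4)
Conditions: LiAlH4, THF, 0 °C; Rochelle salt
Reagents that add atoms: none
Why: Hydride reduction opens the aryl lactone to phenol plus primary alcohol and reduces the ketone, which avoids any base-induced Dieckmann attack of the methyl ketone on the aryl ester.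

**Step 14**
Reactants: 24 (2R)-3-Cyp-2-{(1S)-1-[2-hydroxy-4,6-dimethoxy-3,5-bis(TBSOCH2)phenyl]-3-methylbutyl}-2-methylpentane-1,4-diol
Product: 25 (2R)-3-Cyp-2-methyl-2-{(1S)-3-methyl-1-[2,4,6-trimethoxy-3,5-bis(TBSOCH2)phenyl]butyl}pentane-1,4-diol
Conditions: MeI, K2CO3, acetone, 40 °C
Reagents that add atoms: iodomethane, CI
Why: Williamson etherification is selective for the phenoxide over the aliphatic alcohols and removes the free phenol that could form quinone methides or add to the later enone.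

**Step 15**
Reactants: 25 (2R)-3-Cyp-2-methyl-2-{(1S)-3-methyl-1-[2,4,6-trimethoxy-3,5-bis(TBSOCH2)phenyl]butyl}pentane-1,4-diol
Product: 26 (2R)-3-Cyp-2-methyl-2-{(1R)-3-methyl-1-[2,4,6-trimethoxy-3,5-bis(TBSOCH2)phenyl]butyl}-4-oxopentanal (epimers at C-3)
Conditions: (COCl)2, DMSO, CH2Cl2, −78 °C; Et3N, −78 → 0 °C
Reagents that add atoms: none
Why: Swern oxidation activates both hydroxyls before base is added, so the 1,4-diol goes to the keto aldehyde without lactol over-oxidation to a lactone.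

**Step 16**
Reactants: 26 (2R)-3-Cyp-2-methyl-2-{(1R)-3-methyl-1-[2,4,6-trimethoxy-3,5-bis(TBSOCH2)phenyl]butyl}-4-oxopentanal
Product: 27 (4R,5R)-5-Cyp-4-methyl-4-{(1S)-3-methyl-1-[2,4,6-trimethoxy-3,5-bis(TBSOCH2)phenyl]butyl}cyclopent-2-en-1-one
Conditions: KOH, MeOH–THF, rt → 40 °C
Reagents that add atoms: none
Why: Intramolecular aldol condensation of the methyl ketone onto the non-enolisable neopentyl aldehyde closes the five-membered ring, and the enolisable CH(Cyp) centre equilibrates to the isomer with the cyclopropyl trans to the bulky CH(i-Bu)Ar arm (5R), so both epimers converge.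

**Step 17**
Reactants: 27 (4R,5R)-5-Cyp-4-methyl-4-{(1S)-3-methyl-1-[2,4,6-trimethoxy-3,5-bis(TBSOCH2)phenyl]butyl}cyclopent-2-en-1-one
Product: 28 (2R,3R)-2-Cyp-3-methyl-3-{(1S)-3-methyl-1-[2,4,6-trimethoxy-3,5-bis(TBSOCH2)phenyl]butyl}cyclopentan-1-one
Conditions: H2 (1 atm), 10% Pd/C, EtOAc, rt
Reagents that add atoms: none
Why: Catalytic hydrogenation of the disubstituted enone C=C creates no new stereocentre and leaves the alkylcyclopropane, the ketone and the benzylic silyl ethers intact in a neutral aprotic solvent.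

**Step 18**
Reactants: 28 (2R,3R)-2-Cyp-3-methyl-3-{(1S)-3-methyl-1-[2,4,6-trimethoxy-3,5-bis(TBSOCH2)phenyl]butyl}cyclopentan-1-one
Product: 29 (2R,3R)-2-Cyp-3-{(1S)-1-[3,5-bis(hydroxymethyl)-2,4,6-trimethoxyphenyl]-3-methylbutyl}-3-methylcyclopentan-1-one
Conditions: TBAF, THF, 0 °C → rt
Reagents that add atoms: none
Why: Fluoride desilylation frees both benzylic alcohols without acid, which would ionise these electron-rich benzylic positions and cleave the ketal.

**Step 19**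
Reactants: 29 (2R,3R)-2-Cyp-3-{(1S)-1-[3,5-bis(hydroxymethyl)-2,4,6-trimethoxyphenyl]-3-methylbutyl}-3-methylcyclopentan-1-one
Product: 30 (2R,3R)-2-Cyp-3-{(1S)-1-(3,5-diformyl-2,4,6-trimethoxyphenyl)-3-methylbutyl}-3-methylcyclopentan-1-one
Conditions: Dess–Martin periodinane, NaHCO3, CH2Cl2, 0 °C → rt
Reagents that add atoms: none
Why: Buffered Dess–Martin oxidation converts both hindered benzylic alcohols into the aryl dialdehyde without affecting ketone, ketal or cyclopropane.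

**Step 20**
Reactants: 30 (2R,3R)-2-Cyp-3-{(1S)-1-(3,5-diformyl-2,4,6-trimethoxyphenyl)-3-methylbutyl}-3-methylcyclopentan-1-one
Product: 31 (2R,3R)-2-Cyp-3-{(1S)-1-(3,5-diformyl-2,4,6-trihydroxyphenyl)-3-methylbutyl}-3-methylcyclopentan-1-one
Conditions: p-TolSLi (12 equiv), HMPA–toluene, 110 °C; then cold dilute HCl to pH 4
Reagents that add atoms: none
Why: SN2 O-demethylation by thiolate is fast for the three methoxy groups ortho/para to formyl groups and, being non-acidic, spares cyclopropane and ketal, while the mildly basic medium keeps the α-stereocentre at its thermodynamic configuration.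

**Step 21**
Reactants: 31 (2R,3R)-2-Cyp-3-{(1S)-1-(3,5-diformyl-2,4,6-trihydroxyphenyl)-3-methylbutyl}-3-methylcyclopentan-1-one
Product: 32 macrocarpal N
Conditions: 1 M HCl, THF, rt
Reagents that add atoms: water, O
Why: Mild acid-catalysed ketal hydrolysis releases the side-chain methyl ketone under conditions the phloroglucinol dialdehyde and the alkylcyclopropane tolerate.

**Compound list**
1 | 3-methylbutanal | CC(C)CC=O | starting material
2 | (E)-5-methylhex-2-enal | CC(C)C/C=C/C=O | intermediate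
3 | 3,5-dimethoxyphenol | COc1cc(O)cc(OC)c1 | starting material
4 | (4S)-4-isobutyl-5,7-dimethoxychroman-2-ol (both anomers) | OC1C[C@H](CC(C)C)c2c(OC)cc(OC)cc2O1 | intermediate
5 | (4S)-4-isobutyl-5,7-dimethoxychroman-2-one | O=C1C[C@H](CC(C)C)c2c(OC)cc(OC)cc2O1 | intermediate
6 | chromanone lithium enolate (of 5) | [Li+].[O-]C1=C[C@H](CC(C)C)c2c(OC)cc(OC)cc2O1 | intermediate
7 | (3S,4S)-4-isobutyl-5,7-dimethoxy-3-methylchroman-2-one | O=C1[C@@H](C)[C@H](CC(C)C)c2c(OC)cc(OC)cc2O1 | intermediate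
8 | (3S,4S)-4-isobutyl-5,7-dimethoxy-3-methyl-2-oxochromane-6,8-dicarbaldehyde | O=C1[C@@H](C)[C@H](CC(C)C)c2c(OC)c(C=O)c(OC)c(C=O)c2O1 | intermediate
9 | (3S,4S)-6,8-bis(hydroxymethyl)-4-isobutyl-5,7-dimethoxy-3-methylchroman-2-one | O=C1[C@@H](C)[C@H](CC(C)C)c2c(OC)c(CO)c(OC)c(CO)c2O1 | intermediate
10 | (3S,4S)-6,8-bis(TBSOCH2)-4-isobutyl-5,7-dimethoxy-3-methylchroman-2-one | O=C1[C@@H](C)[C@H](CC(C)C)c2c(OC)c(CO[Si](C)(C)C(C)(C)C)c(OC)c(CO[Si](C)(C)C(C)(C)C)c2O1 | intermediate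
11 | (+)-2-carene, (1S,6R)-3,7,7-trimethylbicyclo[4.1.0]hept-2-ene | CC1=C[C@H]2[C@@H](CC1)C2(C)C | starting material
12 | secondary ozonide of 11 (1,2,4-trioxolane across former C2/C3) | CC12CC[C@@H]3[C@H](C(OO1)O2)C3(C)C | intermediate
13 | (1S,3R)-2,2-dimethyl-3-(3-oxobutyl)cyclopropane-1-carbaldehyde | CC(=O)CC[C@@H]1[C@H](C=O)C1(C)C | intermediate
14 | nitroethane | CC[N+](=O)[O-] | starting material
15 | nitro alcohol, 4-[cis-3-(1-hydroxy-2-nitropropyl)-2,2-dimethylcyclopropyl]butan-2-one (diastereomers at the two new carbons) | CC(=O)CC[C@@H]1[C@H](C(O)C(C)[N+](=O)[O-])C1(C)C | intermediate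
16 | nitro mesylate (methanesulfonate of 15) | CC(=O)CC[C@@H]1[C@H](C(OS(C)(=O)=O)C(C)[N+](=O)[O-])C1(C)C | intermediate
17 | 4-[(1R,3R)-2,2-dimethyl-3-((E)-2-nitroprop-1-en-1-yl)cyclopropyl]butan-2-one | CC(=O)CC[C@@H]1[C@H](/C=C(\C)[N+](=O)[O-])C1(C)C | intermediate
18 | 2-{2-[(1R,3R)-2,2-dimethyl-3-((E)-2-nitroprop-1-en-1-yl)cyclopropyl]ethyl}-2-methyl-1,3-dioxolane | CC1(CC[C@@H]2[C@H](/C=C(\C)[N+](=O)[O-])C2(C)C)OCCO1 | intermediate
19 | silylated lactone lithium enolate (of 10) | [Li+].[O-]C1=C(C)[C@H](CC(C)C)c2c(OC)c(CO[Si](C)(C)C(C)(C)C)c(OC)c(CO[Si](C)(C)C(C)(C)C)c2O1 | intermediate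
20 | lithium nitronate (Michael adduct before protonation) | [Li+].CC1(CC[C@@H]2[C@H](C(C(C)=[N+]([O-])[O-])[C@]3(C)C(=O)Oc4c(CO[Si](C)(C)C(C)(C)C)c(OC)c(CO[Si](C)(C)C(C)(C)C)c(OC)c4[C@H]3CC(C)C)C2(C)C)OCCO1 | intermediate
21 | (3R,4R)-6,8-bis(TBSOCH2)-3-(1-Cyp-2-nitropropyl)-4-isobutyl-5,7-dimethoxy-3-methylchroman-2-one (epimers at both side-chain CH) | CC1(CC[C@@H]2[C@H](C(C(C)[N+](=O)[O-])[C@]3(C)C(=O)Oc4c(CO[Si](C)(C)C(C)(C)C)c(OC)c(CO[Si](C)(C)C(C)(C)C)c(OC)c4[C@H]3CC(C)C)C2(C)C)OCCO1 | intermediate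
22 | potassium nitronate of 21 | [K+].CC1(CC[C@@H]2[C@H](C(C(C)=[N+]([O-])[O-])[C@]3(C)C(=O)Oc4c(CO[Si](C)(C)C(C)(C)C)c(OC)c(CO[Si](C)(C)C(C)(C)C)c(OC)c4[C@H]3CC(C)C)C2(C)C)OCCO1 | intermediate
23 | (3R,4R)-6,8-bis(TBSOCH2)-3-(1-Cyp-2-oxopropyl)-4-isobutyl-5,7-dimethoxy-3-methylchroman-2-one (epimers at side-chain CH) | CC1(CC[C@@H]2[C@H](C(C(C)=O)[C@]3(C)C(=O)Oc4c(CO[Si](C)(C)C(C)(C)C)c(OC)c(CO[Si](C)(C)C(C)(C)C)c(OC)c4[C@H]3CC(C)C)C2(C)C)OCCO1 | intermediate
24 | (2R)-3-Cyp-2-{(1S)-1-[2-hydroxy-4,6-dimethoxy-3,5-bis(TBSOCH2)phenyl]-3-methylbutyl}-2-methylpentane-1,4-diol (epimers at C-3, C-4) | CC1(CC[C@@H]2[C@H](C(C(C)O)[C@](C)(CO)[C@H](CC(C)C)c3c(O)c(CO[Si](C)(C)C(C)(C)C)c(OC)c(CO[Si](C)(C)C(C)(C)C)c3OC)C2(C)C)OCCO1 | intermediate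
25 | (2R)-3-Cyp-2-methyl-2-{(1S)-3-methyl-1-[2,4,6-trimethoxy-3,5-bis(TBSOCH2)phenyl]butyl}pentane-1,4-diol (epimers at C-3, C-4) | CC1(CC[C@@H]2[C@H](C(C(C)O)[C@](C)(CO)[C@H](CC(C)C)c3c(OC)c(CO[Si](C)(C)C(C)(C)C)c(OC)c(CO[Si](C)(C)C(C)(C)C)c3OC)C2(C)C)OCCO1 | intermediate
26 | (2R)-3-Cyp-2-methyl-2-{(1R)-3-methyl-1-[2,4,6-trimethoxy-3,5-bis(TBSOCH2)phenyl]butyl}-4-oxopentanal (epimers at C-3) | CC1(CC[C@@H]2[C@H](C(C(C)=O)[C@](C)(C=O)[C@H](CC(C)C)c3c(OC)c(CO[Si](C)(C)C(C)(C)C)c(OC)c(CO[Si](C)(C)C(C)(C)C)c3OC)C2(C)C)OCCO1 | intermediate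
27 | (4R,5R)-5-Cyp-4-methyl-4-{(1S)-3-methyl-1-[2,4,6-trimethoxy-3,5-bis(TBSOCH2)phenyl]butyl}cyclopent-2-en-1-one | CC1(CC[C@@H]2[C@H]([C@H]3C(=O)C=C[C@]3(C)[C@H](CC(C)C)c3c(OC)c(CO[Si](C)(C)C(C)(C)C)c(OC)c(CO[Si](C)(C)C(C)(C)C)c3OC)C2(C)C)OCCO1 | intermediate
28 | (2R,3R)-2-Cyp-3-methyl-3-{(1S)-3-methyl-1-[2,4,6-trimethoxy-3,5-bis(TBSOCH2)phenyl]butyl}cyclopentan-1-one | CC1(CC[C@@H]2[C@H]([C@H]3C(=O)CC[C@]3(C)[C@H](CC(C)C)c3c(OC)c(CO[Si](C)(C)C(C)(C)C)c(OC)c(CO[Si](C)(C)C(C)(C)C)c3OC)C2(C)C)OCCO1 | intermediate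
29 | (2R,3R)-2-Cyp-3-{(1S)-1-[3,5-bis(hydroxymethyl)-2,4,6-trimethoxyphenyl]-3-methylbutyl}-3-methylcyclopentan-1-one | CC1(CC[C@@H]2[C@H]([C@H]3C(=O)CC[C@]3(C)[C@H](CC(C)C)c3c(OC)c(CO)c(OC)c(CO)c3OC)C2(C)C)OCCO1 | intermediate
30 | (2R,3R)-2-Cyp-3-{(1S)-1-(3,5-diformyl-2,4,6-trimethoxyphenyl)-3-methylbutyl}-3-methylcyclopentan-1-one | CC1(CC[C@@H]2[C@H]([C@H]3C(=O)CC[C@]3(C)[C@H](CC(C)C)c3c(OC)c(C=O)c(OC)c(C=O)c3OC)C2(C)C)OCCO1 | intermediate
31 | (2R,3R)-2-Cyp-3-{(1S)-1-(3,5-diformyl-2,4,6-trihydroxyphenyl)-3-methylbutyl}-3-methylcyclopentan-1-one (macrocarpal N ethylene ketal) | CC1(CC[C@@H]2[C@H]([C@H]3C(=O)CC[C@]3(C)[C@H](CC(C)C)c3c(O)c(C=O)c(O)c(C=O)c3O)C2(C)C)OCCO1 | intermediate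
32 | macrocarpal N | CC(=O)CC[C@@H]1[C@H]([C@H]2C(=O)CC[C@]2(C)[C@H](CC(C)C)c2c(O)c(C=O)c(O)c(C=O)c2O)C1(C)C | target

**Step count and risks**
Total steps: 21. Longest linear sequence: 18 (steps 1–7, then 11–21); the carene branch (steps 8–10) joins at step 11.

Most likely to fail:

Step 11 (Michael addition that creates the quaternary centre from a tetrasubstituted enolate and a β-branched, α-methyl nitroalkene). Fallback: use the less hindered nitroalkene lacking the α-methyl group and introduce that methyl afterwards. It sets out from 13 (with 10) and rejoins at 24. Henry addition of nitromethane to 13 gives nitro alcohol F1; mesylation gives nitro mesylate F2, which eliminates to the disubstituted (E)-nitroalkene F3; Noyori ketalisation gives dioxolane F4; enolate 19 adds to F4 to give lithium nitronate F5, which is run directly into buffered aqueous TiCl3 to give aldehyde F6; MeMgBr (−78 °C, then warming) adds to the aldehyde and the new alkoxide translactonises onto the aryl ester with release of the phenol, giving γ-butyrolactone F7; LiAlH4 reduction of F7 gives triol 24.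

Step 2 (organocatalytic Friedel–Crafts/hemiacetalisation: ortho versus para attack and ee with an aliphatic enal). Fallback: make the benzylic centre by asymmetric conjugate addition to a preformed coumarin. It sets out from 3 and rejoins at 5, making steps 1–3 unnecessary. Pd(OAc)2/TFA hydroarylation–lactonisation of 3 with ethyl propiolate gives 5,7-dimethoxycoumarin F8; Cu(I)/Josiphos-type catalysed asymmetric conjugate addition of i-BuMgBr (ligand antipode chosen for 4S) with cold NH4Cl quench gives 5.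

Step 5 (the second Rieche formylation on a ring already deactivated by one formyl group and the lactone oxygen). Fallback: introduce both one-carbon units at the alcohol oxidation level with a non-deactivating electrophile. It sets out from 7 and rejoins at 9, bypassing step 6. Double Blanc chloromethylation (MOMCl, cat. ZnCl2, AcOH) gives bis(chloromethyl)chromanone F9; solvolysis (CaCO3, dioxane–H2O, 60 °C) gives diol 9.

**Further compounds**
F1 | step 11 | nitro alcohol, 4-[cis-3-(1-hydroxy-2-nitroethyl)-2,2-dimethylcyclopropyl]butan-2-one | CC(=O)CC[C@@H]1[C@H](C(O)C[N+](=O)[O-])C1(C)C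
F2 | step 11 | nitro mesylate (methanesulfonate of F1) | CC(=O)CC[C@@H]1[C@H](C(OS(C)(=O)=O)C[N+](=O)[O-])C1(C)C
F3 | step 11 | 4-[(1R,3R)-2,2-dimethyl-3-((E)-2-nitroethenyl)cyclopropyl]butan-2-one | CC(=O)CC[C@@H]1[C@H](/C=C/[N+](=O)[O-])C1(C)C
F4 | step 11 | 2-{2-[(1R,3R)-2,2-dimethyl-3-((E)-2-nitroethenyl)cyclopropyl]ethyl}-2-methyl-1,3-dioxolane | CC1(CC[C@@H]2[C@H](/C=C/[N+](=O)[O-])C2(C)C)OCCO1
F5 | step 11 | lithium nitronate of the (3R,4R)-3-(1-Cyp-2-nitroethyl) lactone | [Li+].CC1(CC[C@@H]2[C@H](C(C=[N+]([O-])[O-])[C@]3(C)C(=O)Oc4c(CO[Si](C)(C)C(C)(C)C)c(OC)c(CO[Si](C)(C)C(C)(C)C)c(OC)c4[C@H]3CC(C)C)C2(C)C)OCCO1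
F6 | step 11 | (3R,4R)-6,8-bis(TBSOCH2)-3-(1-Cyp-2-oxoethyl)-4-isobutyl-5,7-dimethoxy-3-methylchroman-2-one | CC1(CC[C@@H]2[C@H](C(C=O)[C@]3(C)C(=O)Oc4c(CO[Si](C)(C)C(C)(C)C)c(OC)c(CO[Si](C)(C)C(C)(C)C)c(OC)c4[C@H]3CC(C)C)C2(C)C)OCCO1
F7 | step 11 | (3R)-4-Cyp-3-{(1R)-1-[2-hydroxy-4,6-dimethoxy-3,5-bis(TBSOCH2)phenyl]-3-methylbutyl}-3,5-dimethyloxolan-2-one | CC1(CC[C@@H]2[C@H](C3C(C)OC(=O)[C@]3(C)[C@H](CC(C)C)c3c(O)c(CO[Si](C)(C)C(C)(C)C)c(OC)c(CO[Si](C)(C)C(C)(C)C)c3OC)C2(C)C)OCCO1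
F8 | step 2 | 5,7-dimethoxycoumarin | COc1cc(OC)c2ccc(=O)oc2c1
F9 | step 5 | (3S,4S)-6,8-bis(chloromethyl)-4-isobutyl-5,7-dimethoxy-3-methylchroman-2-one | O=C1[C@@H](C)[C@H](CC(C)C)c2c(OC)c(CCl)c(OC)c(CCl)c2O1
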